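**Retrosynthetic overview**

1. Target 25 ⇒ selective C15 acetylation, methylalumination/hydroxymethylation of a C13≡C14 alkyne, and reagent-controlled propargylation of the C11 aldehyde 21 (ent-3β-acetoxydrimenal).
2. 21 ⇒ bicyclic enone ester 14: the C6 oxygen is removed via the dienyl triflate and a 1,4-hydrogenation of the C6=C7–C8=C9 diene (which also sets C9), then the C11 ester is taken to the aldehyde.
3. 14 ⇒ acyclic keto alkylidene-acetoacetate 11 by disconnecting C5–C10 (Michael) and C7=C8 (aldol condensation) in one operation; ring A closes first, ring B second.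
4. Enabling feature: in ring B the array C7=C8(CH3)–C9(C11) is a Hagemann-ester retron once a carbonyl sits on C6. That carbonyl makes C5 and C7 the two nucleophilic ends of an acetone unit, C10=C9(CO2Me)–C8(=O)CH3 is the matching 1,3-bis-electrophile, and the C4–C3–C2–C1 tether makes the first closure six-membered.
5. 11 ⇒ 2,2-dimethylpent-4-enal (1), a masked 3-oxobutyl Grignard reagent (from 2) and methyl acetoacetate (9); C3 is set by CBS reduction and relays to C10.

Key step: step 8

Assumption: the target is read as (3R,5S,9R,10R,11S,13E)-11-hydroxylabda-7,13-diene-3,15-diyl diacetate (an ent-labdane); drimane/labdane numbering (decalin C1–C10, C11 on C9, side chain C12–C15) is used for all ring compounds.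
Assumption: B-allenyldiisopinocampheylborane is taken to show the same facial preference toward aldehydes as its allyl analogue.

**Route**

Step 1
Reactants: 1 2,2-dimethylpent-4-enal; 2 2-(2-bromoethyl)-2-methyl-1,3-dioxolane
Product: 4 rac-4,4-dimethyl-1-(2-methyl-1,3-dioxolan-2-yl)hept-6-en-3-ol, via Grignard reagent 3 (not isolated)
Conditions: Mg, THF, 25–30 °C (2 → 3); then 1, −20 → 0 °C; aq. NH4Cl
Reagents that add atoms: none
Why: Grignard addition of a masked 3-oxobutyl nucleophile to a non-enolisable neopentyl aldehyde is reliable; the carbinol centre forms racemic and is reset in steps 2 and 3.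

Step 2
Reactants: 4 rac-4,4-dimethyl-1-(2-methyl-1,3-dioxolan-2-yl)hept-6-en-3-ol
Product: 5 4,4-dimethyl-1-(2-methyl-1,3-dioxolan-2-yl)hept-6-en-3-one
Conditions: Dess–Martin periodinane, pyridine, CH2Cl2, 0 °C → rt
Reagents that add atoms: none
Why: Dess–Martin oxidation of a hindered secondary alcohol should proceed cleanly, and the pyridine buffer protects the acid-labile dioxolane.

Step 3
Reactants: 5 4,4-dimethyl-1-(2-methyl-1,3-dioxolan-2-yl)hept-6-en-3-one
Product: 6 (3R)-4,4-dimethyl-1-(2-methyl-1,3-dioxolan-2-yl)hept-6-en-3-ol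
Conditions: (S)-2-methyl-CBS-oxazaborolidine (0.2 equiv), catecholborane, toluene, −40 → −20 °C; MeOH, then aq. NaOH wash
Reagents that add atoms: none
Why: Corey–Bakshi–Shibata reduction, in which the tertiary alkyl group acts as the large substituent so that the (S)-catalyst should deliver hydride to give the 3R carbinol, while catecholborane leaves the terminal alkene untouched at this temperature.

Step 4
Reactants: 6 (3R)-4,4-dimethyl-1-(2-methyl-1,3-dioxolan-2-yl)hept-6-en-3-ol
Product: 7 (3R)-4,4-dimethyl-1-(2-methyl-1,3-dioxolan-2-yl)hept-6-en-3-yl acetate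
Conditions: Ac2O, DMAP (cat.), pyridine, 40 °C
Reagents that add atoms: acetic anhydride, CC(=O)OC(C)=O
Why: DMAP-catalysed acetylation of the hindered alcohol gives an acid-stable mask for the C3 hydroxyl, which would otherwise form hemiketals with either ketone of the later intermediates.

Step 5
Reactants: 7 (3R)-4,4-dimethyl-1-(2-methyl-1,3-dioxolan-2-yl)hept-6-en-3-yl acetate
Product: 8 (5R)-6,6-dimethyl-2-oxonon-8-en-5-yl acetate
Conditions: 1 M aq. HCl, THF, rt
Reagents that add atoms: water, O
Why: acid-catalysed ketal hydrolysis frees the methyl ketone, and the acetate and the alkene are stable to dilute acid at room temperature.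

Step 6
Reactants: 8 (5R)-6,6-dimethyl-2-oxonon-8-en-5-yl acetate; 9 methyl acetoacetate
Product: 10 methyl (6R)-6-acetoxy-2-acetyl-3,7,7-trimethyldeca-2,9-dienoate (E/Z mixture)
Conditions: TiCl4, pyridine, THF, 0 °C → rt
Reagents that add atoms: none
Why: Knoevenagel condensation under TiCl4/pyridine activation should condense the unhindered methyl ketone with the active methylene compound; no stereocentre is formed, and the E, Z and deconjugated olefin isomers all converge in step 8.

Step 7
Reactants: 10 methyl (6R)-6-acetoxy-2-acetyl-3,7,7-trimethyldeca-2,9-dienoate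
Product: 11 methyl (6R)-6-acetoxy-2-acetyl-3,7,7-trimethyl-9-oxodec-2-enoate (E/Z mixture)
Conditions: PdCl2 (0.1 equiv), CuCl, O2 (1 atm), DMF/H2O 7:1, rt
Reagents that add atoms: water, O
Why: Wacker oxidation should convert the terminal alkene into the methyl ketone with Markovnikov selectivity, while the electron-poor tetrasubstituted alkylidene does not compete for palladium.

Step 8
Reactants: 11 methyl (6R)-6-acetoxy-2-acetyl-3,7,7-trimethyl-9-oxodec-2-enoate
Product: 14 methyl (3R,5S,10R)-3-acetoxy-6-oxodrim-7-en-11-oate (C9 epimers), via Michael adduct 12 (not isolated), via ketol 13 (not isolated)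
Conditions: TsOH·H2O (0.3 equiv), toluene (0.01 M), 80 °C, then reflux with Dean–Stark trap
Reagents that add atoms: none
Why: Acid-catalysed enolisation of the C6 methyl ketone toward C5 is followed by conjugate (Michael) addition of that enol to the protonated alkylidene acetoacetate (C5–C10), and the 1,5-diketone 12 then undergoes aldol addition of its C7 enol to the C8 ketone and dehydration (C7=C8). The closest known reaction types are the acid-catalysed Robinson annulation and the Hagemann ester synthesis (Michael addition to an alkylidene acetoacetate, then aldol condensation to a 3-methylcyclohex-2-enone-4-carboxylate). Ring A closes 6-(enolexo)-exo-trig (C5 onto C10; the C7 enol could only form an eight-membered ring), and ring B closes 6-(enolexo)-exo-trig (C7 onto the C8 carbonyl) and is made irreversible by loss of water. C10 is set in a chair transition state with the C3 acetoxy group equatorial, the C10 methyl axial and the bulky alkylidene terminus equatorial; C5 is epimerisable next to the C6 ketone and should settle as the trans ring fusion; C9 is not controlled and is erased in step 9. The step needs facial selectivity at C10 and regioselectivity in the aldol: the first rests on the equatorial preference of the acetoxy group, which is modest, so the C10 epimer may have to be separated. The second rests on the alternative aldol (acetoacetate methyl onto C6) having to attack a carbonyl whose neighbour C5 lies between two quaternary carbons and to place a vinylic methyl against the equatorial C4 methyl.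

Step 9
Reactants: 14 methyl (3R,5S,10R)-3-acetoxy-6-oxodrim-7-en-11-oate
Product: 16 methyl (3R,5S,10R)-3-acetoxy-6-(trifluoromethanesulfonyloxy)drima-6,8-dien-11-oate, via sodium dienolate 15 (not isolated)
Conditions: NaH (1.1 equiv), THF/DMF, 0 °C; then PhNTf2, 0 °C → rt
Reagents that add atoms: N-phenylbis(trifluoromethanesulfonimide), O=S(=O)(N(c1ccccc1)S(=O)(=O)C(F)(F)F)C(F)(F)F
Why: the C9 hydrogen (α to the ester, γ to the enone) is by far the most acidic, so the extended enolate should form and be sulfonylated on the ketone oxygen (enol triflate formation), which avoids any addition to the very hindered C6 carbonyl carbon and removes the uncontrolled C9 centre.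

Step 10
Reactants: 16 methyl (3R,5S,10R)-3-acetoxy-6-(trifluoromethanesulfonyloxy)drima-6,8-dien-11-oate
Product: 17 methyl (3R,5S,10R)-3-acetoxydrima-6,8-dien-11-oate
Conditions: Pd(OAc)2 (5 mol %), PPh3 (10 mol %), HCO2H, Et3N, DMF, 60 °C
Reagents that add atoms: none
Why: palladium-catalysed formate reduction of an enol triflate should replace the triflate by hydrogen without moving the diene, and the ester and acetate are inert.

Step 11
Reactants: 17 methyl (3R,5S,10R)-3-acetoxydrima-6,8-dien-11-oate
Product: 18 methyl (3R,5S,9R,10R)-3-acetoxydrim-7-en-11-oate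
Conditions: (η6-naphthalene)Cr(CO)3 (0.2 equiv), H2 (50 atm), THF, 45 °C
Reagents that add atoms: none
Why: tricarbonylchromium-catalysed 1,4-hydrogenation of a cisoid 1,3-diene adds both hydrogens (to C6 and C9) from the metal-bound face and leaves the C7=C8 olefin; chromium should bind the face opposite the axial C10 and C4 methyl groups, so H9 enters anti to the C10 methyl and sets 9R.

Step 12
Reactants: 18 methyl (3R,5S,9R,10R)-3-acetoxydrim-7-en-11-oate
Product: 19 (3R,5S,9R,10R)-drim-7-ene-3,11-diol
Conditions: LiAlH4, THF, 0 °C → rt; Fieser work-up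
Reagents that add atoms: none
Why: hydride reduction should convert the methyl ester into the primary alcohol and cleave the acetate in the same operation, and C9 is not epimerised because hydride addition outpaces enolisation.

Step 13
Reactants: 19 (3R,5S,9R,10R)-drim-7-ene-3,11-diol
Product: 20 (3R,5S,9R,10R)-3-hydroxydrim-7-en-11-al
Conditions: TEMPO (0.1 equiv), PhI(OAc)2, CH2Cl2, rt
Reagents that add atoms: none
Why: the oxoammonium (TEMPO) oxidation is selective for primary over hindered secondary alcohols and is non-basic, so the β,γ-unsaturated aldehyde should neither epimerise at C9 nor move into conjugation.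

Step 14
Reactants: 20 (3R,5S,9R,10R)-3-hydroxydrim-7-en-11-al
Product: 21 (3R,5S,9R,10R)-11-oxodrim-7-en-3-yl acetate
Conditions: Ac2O, pyridine, DMAP (cat.), CH2Cl2, 0 °C → rt
Reagents that add atoms: acetic anhydride, CC(=O)OC(C)=O
Why: acetylation installs the C3 acetate of the target before the C11 hydroxyl exists, so the two secondary alcohols never have to be differentiated.

Step 15
Reactants: 21 (3R,5S,9R,10R)-11-oxodrim-7-en-3-yl acetate
Product: 22 (3R,5S,9R,10R,11S)-11-hydroxy-11-(prop-2-yn-1-yl)drim-7-en-3-yl acetate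
Conditions: (−)-B-allenyldiisopinocampheylborane [from (+)-α-pinene], Et2O, −78 °C; then HOCH2CH2NH2, rt
Reagents that add atoms: B-allenyldiisopinocampheylborane, C=C=CB([C@@H]1C[C@@H]2C[C@H]([C@H]1C)C2(C)C)[C@@H]1C[C@@H]2C[C@H]([C@H]1C)C2(C)C
Why: asymmetric allenylboration (propargylation) through a closed six-membered transition state, in which the isopinocampheyl groups should direct addition to the Si face and set 11S, overriding the aldehyde's own Felkin–Anh preference (nucleophile anti to quaternary C10), which would favour the 11-epimer.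

Step 16
Reactants: 22 (3R,5S,9R,10R,11S)-11-hydroxy-11-(prop-2-yn-1-yl)drim-7-en-3-yl acetate
Product: 24 (3R,5S,9R,10R,11S,13E)-11,15-dihydroxylabda-7,13-dien-3-yl acetate, via alkenylalane 23 (not isolated)
Conditions: AlMe3, Cp2ZrCl2 (0.25 equiv), H2O (1 equiv), CH2Cl2, −25 → 0 °C; then (CH2O)n, 0 °C → rt; aq. Rochelle salt
Reagents that add atoms: trimethylaluminium, C[Al](C)C; formaldehyde (as paraformaldehyde), C=O
Why: zirconium-catalysed methylalumination (Negishi carboalumination) adds methyl and aluminium syn across the terminal alkyne with methyl on the internal carbon, and capture of the alkenylalane by formaldehyde with retention should fix the 13E geometry.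

Step 17
Reactants: 24 (3R,5S,9R,10R,11S,13E)-11,15-dihydroxylabda-7,13-dien-3-yl acetate
Product: 25 (3R,5S,9R,10R,11S,13E)-11-hydroxylabda-7,13-diene-3,15-diyl diacetate
Conditions: Ac2O (1.1 equiv), 2,4,6-collidine, CH2Cl2, −20 → 0 °C
Reagents that add atoms: acetic anhydride, CC(=O)OC(C)=O
Why: the primary allylic alcohol should be acetylated much faster than the secondary C11 alcohol shielded by C9 and C10, so one equivalent of anhydride with a weak base at low temperature should give the target.

**Compound list**

1 | 2,2-dimethylpent-4-enal | C=CCC(C)(C)C=O | starting material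
2 | 2-(2-bromoethyl)-2-methyl-1,3-dioxolane | CC1(CCBr)OCCO1 | starting material
3 | [2-(2-methyl-1,3-dioxolan-2-yl)ethyl]magnesium bromide | CC1(CC[Mg]Br)OCCO1 | intermediate
4 | rac-4,4-dimethyl-1-(2-methyl-1,3-dioxolan-2-yl)hept-6-en-3-ol | CC1(CCC(O)C(C)(C)CC=C)OCCO1 | intermediate
5 | 4,4-dimethyl-1-(2-methyl-1,3-dioxolan-2-yl)hept-6-en-3-one | CC1(CCC(=O)C(C)(C)CC=C)OCCO1 | intermediate
6 | (3R)-4,4-dimethyl-1-(2-methyl-1,3-dioxolan-2-yl)hept-6-en-3-ol | C=CCC(C)(C)[C@H](O)CCC1(C)OCCO1 | intermediate
7 | (3R)-4,4-dimethyl-1-(2-methyl-1,3-dioxolan-2-yl)hept-6-en-3-yl acetate | C=CCC(C)(C)[C@H](OC(C)=O)CCC1(C)OCCO1 | intermediate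
8 | (5R)-6,6-dimethyl-2-oxonon-8-en-5-yl acetate | C=CCC(C)(C)[C@H](OC(C)=O)CCC(C)=O | intermediate
9 | methyl acetoacetate (methyl 3-oxobutanoate) | CC(=O)CC(=O)OC | starting material
10 | methyl (6R)-6-acetoxy-2-acetyl-3,7,7-trimethyldeca-2,9-dienoate (E/Z mixture) | C=CCC(C)(C)[C@H](OC(C)=O)CCC(C)=C(C(C)=O)C(=O)OC | intermediate
11 | methyl (6R)-6-acetoxy-2-acetyl-3,7,7-trimethyl-9-oxodec-2-enoate (E/Z mixture) | CC(=O)CC(C)(C)[C@H](OC(C)=O)CCC(C)=C(C(C)=O)C(=O)OC | intermediate
12 | methyl 2-[(1R,2S,4R)-4-acetoxy-2-acetyl-1,3,3-trimethylcyclohexyl]-3-oxobutanoate (Michael adduct, mixture at the side-chain carbon) | CC(=O)[C@@H]1C(C)(C)[C@H](OC(C)=O)CC[C@@]1(C)C(C(C)=O)C(=O)OC | intermediate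
13 | methyl (3R,5S,10R)-3-acetoxy-8-hydroxy-6-oxodriman-11-oate (ketol, mixture at C8 and C9) | COC(=O)C1C(C)(O)CC(=O)[C@@H]2C(C)(C)[C@H](OC(C)=O)CC[C@]21C | intermediate
14 | methyl (3R,5S,10R)-3-acetoxy-6-oxodrim-7-en-11-oate (C9 epimers) | COC(=O)C1C(C)=CC(=O)[C@@H]2C(C)(C)[C@H](OC(C)=O)CC[C@]21C | intermediate
15 | sodium (3R,5S,10R)-3-acetoxy-11-methoxy-11-oxodrima-6,8-dien-6-olate (extended enolate of 14) | [Na+].COC(=O)C1=C(C)C=C([O-])[C@@H]2C(C)(C)[C@H](OC(C)=O)CC[C@]21C | intermediate
16 | methyl (3R,5S,10R)-3-acetoxy-6-(trifluoromethanesulfonyloxy)drima-6,8-dien-11-oate | COC(=O)C1=C(C)C=C(OS(=O)(=O)C(F)(F)F)[C@@H]2C(C)(C)[C@H](OC(C)=O)CC[C@]21C | intermediate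
17 | methyl (3R,5S,10R)-3-acetoxydrima-6,8-dien-11-oate | COC(=O)C1=C(C)C=C[C@@H]2C(C)(C)[C@H](OC(C)=O)CC[C@]21C | intermediate
18 | methyl (3R,5S,9R,10R)-3-acetoxydrim-7-en-11-oate | COC(=O)[C@@H]1C(C)=CC[C@@H]2C(C)(C)[C@H](OC(C)=O)CC[C@]21C | intermediate
19 | (3R,5S,9R,10R)-drim-7-ene-3,11-diol | OC[C@@H]1C(C)=CC[C@@H]2C(C)(C)[C@H](O)CC[C@]21C | intermediate
20 | (3R,5S,9R,10R)-3-hydroxydrim-7-en-11-al | O=C[C@@H]1C(C)=CC[C@@H]2C(C)(C)[C@H](O)CC[C@]21C | intermediate
21 | (3R,5S,9R,10R)-11-oxodrim-7-en-3-yl acetate | O=C[C@@H]1C(C)=CC[C@@H]2C(C)(C)[C@H](OC(C)=O)CC[C@]21C | intermediate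
22 | (3R,5S,9R,10R,11S)-11-hydroxy-11-(prop-2-yn-1-yl)drim-7-en-3-yl acetate | C#CC[C@H](O)[C@@H]1C(C)=CC[C@@H]2C(C)(C)[C@H](OC(C)=O)CC[C@]21C | intermediate
23 | (13E)-alkenyldimethylalane of 22 with C11 dimethylaluminium alkoxide | C[Al](C)/C=C(\C)C[C@H](O[Al](C)C)[C@@H]1C(C)=CC[C@@H]2C(C)(C)[C@H](OC(C)=O)CC[C@]21C | intermediate
24 | (3R,5S,9R,10R,11S,13E)-11,15-dihydroxylabda-7,13-dien-3-yl acetate | OC/C=C(\C)C[C@H](O)[C@@H]1C(C)=CC[C@@H]2C(C)(C)[C@H](OC(C)=O)CC[C@]21C | intermediate
25 | (3R,5S,9R,10R,11S,13E)-11-hydroxylabda-7,13-diene-3,15-diyl diacetate | CC(=O)OC/C=C(\C)C[C@H](O)[C@@H]1C(C)=CC[C@@H]2C(C)(C)[C@H](OC(C)=O)CC[C@]21C | target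

**Step count**

Total step count: 17. Longest linear sequence: 17 steps (from 1 to 25).

**Steps most likely to fail**

Step 8. The acid-generated C5 enol may add too slowly to the fully substituted C10, so that deconjugation or vinylogous aldol reactions of the acceptor, or the alternative aldol closure, take over; facial discrimination at C10 by the remote acetoxy group may also be weak. The fallback sets out from 11 and returns at 14: the donor is activated as a preformed enamine and the two ring closures are run separately. Condensation of 11 with pyrrolidine (4 Å molecular sieves, benzene) should give the C5=C6 enamine, methyl (6R)-6-acetoxy-2-acetyl-3,7,7-trimethyl-9-(pyrrolidin-1-yl)deca-2,8-dienoate F1, the only enamine that can cyclise through a six-membered transition state. Its Stork enamine Michael addition onto C10 should give the ring A enamine, methyl 2-{(1R,2S,4R)-4-acetoxy-1,3,3-trimethyl-2-[1-(pyrrolidin-1-yl)ethenyl]cyclohexyl}-3-oxobutanoate F2. Hydrolysis (aq. AcOH/NaOAc) would free the diketone 12, isolated in this variant, and a separate classical 1,5-diketone cyclodehydration (TsOH, benzene, Dean–Stark) would close ring B to 14.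

Step 11. Coordination of the chromium fragment to a diene with a fully substituted terminus next to the quaternary C10 may be too slow, or diene isomerisation may compete. The fallback sets out from 17 and returns at 18 and makes no new compound (F0). It is an electron-transfer reduction of the dienoate with SmI2 (THF/HMPA, t-BuOH, −78 °C), a dissolving-metal-type 1,6-reduction of a 2,4-dienoate to a 3-enoate rather than a catalytic hydrogenation. Hydrogen is delivered first to C6 and then, by kinetic protonation from the face opposite the C10 methyl, to C9.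

Step 15. The reagent has to override the aldehyde's own Felkin–Anh preference (a mismatched pairing) at a carbonyl shielded by C10 and the C8 methyl, so facial selectivity may be eroded. The fallback sets out from 21 and returns at 22, and uses substrate control instead. Zinc-mediated Barbier propargylation (propargyl bromide, Zn, THF/aq. NH4Cl) should give mainly the Felkin–Anh product, (3R,5S,9R,10R,11R)-11-hydroxy-11-(prop-2-yn-1-yl)drim-7-en-3-yl acetate F3. Buffered Dess–Martin oxidation would give the ketone (3R,5S,9R,10R)-11-oxo-11-(prop-2-yn-1-yl)drim-7-en-3-yl acetate F4. Reduction with LiBH(s-Bu)3 at −78 °C, in which hydride takes the Felkin–Anh trajectory that carbon took before, should then give the 11S alcohol 22.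

Further compounds
F1 | step 8 | methyl (6R)-6-acetoxy-2-acetyl-3,7,7-trimethyl-9-(pyrrolidin-1-yl)deca-2,8-dienoate | CC(=CC(C)(C)[C@H](OC(C)=O)CCC(C)=C(C(C)=O)C(=O)OC)N1CCCC1
F2 | step 8 | methyl 2-{(1R,2S,4R)-4-acetoxy-1,3,3-trimethyl-2-[1-(pyrrolidin-1-yl)ethenyl]cyclohexyl}-3-oxobutanoate | C=C(N1CCCC1)[C@@H]1C(C)(C)[C@H](OC(C)=O)CC[C@@]1(C)C(C(C)=O)C(=O)OC
F0 | step 11 | none | none
F3 | step 15 | (3R,5S,9R,10R,11R)-11-hydroxy-11-(prop-2-yn-1-yl)drim-7-en-3-yl acetate | C#CC[C@@H](O)[C@@H]1C(C)=CC[C@@H]2C(C)(C)[C@H](OC(C)=O)CC[C@]21C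
F4 | step 15 | (3R,5S,9R,10R)-11-oxo-11-(prop-2-yn-1-yl)drim-7-en-3-yl acetate | C#CCC(=O)[C@@H]1C(C)=CC[C@@H]2C(C)(C)[C@H](OC(C)=O)CC[C@]21C
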